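**Plan**
- Retrosynthesis: first the phenol O–H is masked as a benzyl ether; then the C2–C3 bond of the docosanoyl chain is cut, giving an iodoacetate ester of O‑benzyl tyrosol and icos‑1‑ene; last the ester C–O bond is cut (alcohol + iodoacetic acid).
- Enabling feature: C2 lies α to the ester carbonyl C1, so a C2–I bond is weak and gives an electrophilic radical. C3 is the unhindered terminal sp2 carbon of a monosubstituted alkene. Both carbons are donors in polar chemistry (enolate carbon and alkene terminus) and are joined through the radical; the para‑disubstituted benzene ring is a spectator.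
- Forward: benzylate the phenol, esterify with iodoacetic acid, join the chain by iodine atom‑transfer radical addition to icos‑1‑ene and remove the iodine in the same flask, then cleave the benzyl ether.
- No ring is formed. The target has no stereocentre; the one transient stereocentre (C4–I, racemic) is erased in the step that creates it.

Key step: step 3

Remark: tyrosol, iodoacetic acid and icos‑1‑ene are taken as commercial materials.

**Step 1**
Reactants: 1 tyrosol [4‑(2‑hydroxyethyl)phenol]
Product: 2 2‑[4‑(benzyloxy)phenyl]ethanol
Conditions: BnBr (1.05 equiv), K2CO3, acetone, reflux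
Reagents that add atoms: benzyl bromide, BrCc1ccccc1
Why: Williamson ether synthesis; carbonate deprotonates only the phenol (far more acidic than the primary alcohol), so alkylation should occur at the aryl oxygen alone.

**Step 2**
Reactants: 2 2‑[4‑(benzyloxy)phenyl]ethanol; 3 iodoacetic acid
Product: 4 2‑[4‑(benzyloxy)phenyl]ethyl iodoacetate
Conditions: DCC (1.1 equiv), DMAP (5 mol %), CH2Cl2, 0 °C, dark
Reagents that add atoms: none
Why: Steglich esterification of a primary alcohol with an activated acid; low temperature and a small DMAP charge should keep N‑alkylation by the iodoacetate in check.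

**Step 3**
Reactants: 4 2‑[4‑(benzyloxy)phenyl]ethyl iodoacetate; 5 icos‑1‑ene (2 equiv)
Product: 7 2‑[4‑(benzyloxy)phenyl]ethyl docosanoate, via racemic 4‑iodo ester 6 (not isolated)
Conditions: Et3B (3 × 0.1 equiv), air, CH2Cl2, rt; then Bu3SnH (1.2 equiv), Et3B (0.1 equiv), air, rt
Reagents that add atoms: none
Why: Ethyl radicals from Et3B/O2 abstract iodine from 4; the electrophilic alkoxycarbonylmethyl radical adds to the unsubstituted terminal carbon of 5 (new C2–C3 bond), and the secondary C4 radical takes iodine from a further molecule of 4 to give 6 and carry the chain. The closest known reaction type is the Kharasch‑type iodine atom‑transfer radical addition of α‑iodo esters to terminal alkenes, followed here in the same flask by a tin hydride radical deiodination under Et3B/O2 initiation. No ring is closed. The only new stereocentre, C4 of 6, arises without control as a racemate and is erased when C–I becomes C–H. The step needs regioselectivity (attack at the terminal CH2, secured by its lack of hindrance and by formation of the more substituted radical), single addition instead of telomerisation (secured by polarity matching, since the nucleophilic secondary radical should abstract iodine from the electron‑poor iodoacetate much faster than it adds to a second unactivated alkene) and survival of the γ‑iodo ester against lactonisation (secured by room temperature and immediate reduction). The hydride is added only after 4 is consumed, so that the α‑carbonyl radical is not reduced before it forms the C–C bond.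

**Step 4**
Reactants: 7 2‑[4‑(benzyloxy)phenyl]ethyl docosanoate
Product: 8 2‑(4‑hydroxyphenyl)ethyl docosanoate
Conditions: H2 (1 atm), 10 % Pd/C, EtOAc/THF, rt
Reagents that add atoms: none
Why: Catalytic hydrogenolysis of an aryl benzyl ether; the ester oxygen sits on a homobenzylic carbon and the saturated chain has no reducible group, so only the O–CH2Ph bond should be cleaved.

**Compound list**
1 | tyrosol, 4‑(2‑hydroxyethyl)phenol | OCCc1ccc(O)cc1 | starting material
2 | 2‑[4‑(benzyloxy)phenyl]ethanol | OCCc1ccc(OCc2ccccc2)cc1 | intermediate
3 | iodoacetic acid | OC(=O)CI | starting material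
4 | 2‑[4‑(benzyloxy)phenyl]ethyl iodoacetate | ICC(=O)OCCc1ccc(OCc2ccccc2)cc1 | intermediate
5 | icos‑1‑ene | CCCCCCCCCCCCCCCCCCC=C | starting material
6 | 2‑[4‑(benzyloxy)phenyl]ethyl 4‑iododocosanoate (racemic, formed in the flask) | CCCCCCCCCCCCCCCCCCC(I)CCC(=O)OCCc1ccc(OCc2ccccc2)cc1 | intermediate
7 | 2‑[4‑(benzyloxy)phenyl]ethyl docosanoate | CCCCCCCCCCCCCCCCCCCCCC(=O)OCCc1ccc(OCc2ccccc2)cc1 | intermediate
8 | 2‑(4‑hydroxyphenyl)ethyl docosanoate | CCCCCCCCCCCCCCCCCCCCCC(=O)OCCc1ccc(O)cc1 | target

**Total step count:** 4
**Longest linear sequence:** 4 steps (1 → 2 → 4 → 7 → 8)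

**Steps most likely to fail**

Step 3. The radical chain may stall through poor initiation or slow iodine transfer. The γ‑iodo ester may also cyclise to the γ‑lactone with loss of the arylethyl group before it is reduced, or the adduct radical may add to a second alkene. The fallback makes the same C2–C3 bond as an olefin by polar chemistry. It sets out from 4: PPh3 in toluene at rt should give {2‑[2‑(4‑benzyloxyphenyl)ethoxy]‑2‑oxoethyl}triphenylphosphonium iodide F1. Cold dilute aqueous NaOH/CH2Cl2 should convert it into the stabilised ylide 2‑[4‑(benzyloxy)phenyl]ethyl (triphenylphosphoranylidene)acetate F2. A Wittig reaction in CH2Cl2 with icosanal F3 (from commercial icosan‑1‑ol by TEMPO/PhI(OAc)2 oxidation) should give 2‑[4‑(benzyloxy)phenyl]ethyl (E)‑docos‑2‑enoate F4. Hydrogenation (H2, Pd/C, EtOAc) should then saturate C2=C3 and cleave the benzyl ether in one operation, so the fallback comes back to the route at 8.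

Step 2. DMAP may be quaternised by the iodoacetate, iodide may be displaced by nucleophiles present during the coupling, or the activated acid may rearrange to the N‑acylurea. The fallback sets out from 2: bromoacetyl bromide and pyridine in CH2Cl2 at −10 °C should give 2‑[4‑(benzyloxy)phenyl]ethyl bromoacetate F5. A Finkelstein exchange (NaI, acetone, rt) then comes back to the route at 4.

Step 4. The palladium surface may be poisoned by traces of organotin or iodide carried over from step 3, leaving the hydrogenolysis incomplete. The fallback replaces the heterogeneous reduction by a non‑reductive Lewis‑acid cleavage of the ArO–CH2Ph bond. It sets out from 7: BCl3 and pentamethylbenzene (cation scavenger) in CH2Cl2 at −78 °C should leave the alkyl ester untouched and come back to the route at 8. It makes no new compound (entry F0).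

**Further compounds**
F1 | step 3 | {2‑[2‑(4‑benzyloxyphenyl)ethoxy]‑2‑oxoethyl}triphenylphosphonium iodide | [I-].O=C(C[P+](c1ccccc1)(c1ccccc1)c1ccccc1)OCCc1ccc(OCc2ccccc2)cc1
F2 | step 3 | 2‑[4‑(benzyloxy)phenyl]ethyl (triphenylphosphoranylidene)acetate | O=C(C=P(c1ccccc1)(c1ccccc1)c1ccccc1)OCCc1ccc(OCc2ccccc2)cc1
F3 | step 3 | icosanal | CCCCCCCCCCCCCCCCCCCC=O
F4 | step 3 | 2‑[4‑(benzyloxy)phenyl]ethyl (E)‑docos‑2‑enoate | CCCCCCCCCCCCCCCCCCC/C=C/C(=O)OCCc1ccc(OCc2ccccc2)cc1
F5 | step 2 | 2‑[4‑(benzyloxy)phenyl]ethyl bromoacetate | BrCC(=O)OCCc1ccc(OCc2ccccc2)cc1
F0 | step 4 | none | none
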